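The C4–C4a bond of the chromanone is the bond to cut. The quaternary carbon C2 of the pyranone ring has, besides O1 and methyl, two methylene neighbours: C3 inside the ring and C1′ at the root of the side chain. Traced back to a pair of equal allyl groups, C2 is a prochiral ether carbon, and joining either allyl group to the arene makes it a stereocentre. One enantioselective 6-exo Heck cyclisation therefore forms C4–C4a, closes the pyran ring, fixes C2 and leaves a 4-methylene group (latent ketone) plus one allyl group. The precursor is the 2-iodoaryl ether of 4-methylhepta-1,6-dien-4-ol, with bromine para to iodine and a silylated phenol oxygen para to the ether oxygen.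

Key step: step 5

Assumption: which antipode of BINAP leads to (S) at C2 cannot be derived safely for this tether. (R)-BINAP is written, and the equally available (S)-BINAP replaces it if the sense proves opposite.

Design remarks
- **Iodine source.** Iodine comes in with the purchased arene. Making the C–I bond after the ether (amine, diazonium salt, iodide) would generate an aryl radical ortho to the O–C(allyl)2 unit. Radical 6-exo closure onto an allyl arm should then outrun iodine capture and destroy the prochiral substrate. Acidic diazotisation would also endanger the tertiary ether.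
- **Protecting group.** The phenol is masked as a TIPS ether, which is possible because protection follows the alkoxide step. It is removed by buffered fluoride, so the finished chromanone never meets acid or base, and its bulk crowds the neighbouring C–Br bond during the Heck step.
- **Side chain.** The side chain is finished through an acrylate. A tertiary allylic alcohol partner would save one step, but it would leave two alkenes of similar reactivity at the cleavage or reduction stage. Here only one alkene responds to the reagent at each stage.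
- **Timing of the ketone.** A 2,2-disubstituted chroman-4-one can racemise by retro-oxa-Michael opening and reclosure, so the C4 ketone exists only in the last two steps.

Step 1
Reactants: 1 4-methylhepta-1,6-dien-4-ol; 2 4-fluoro-3-iodobenzaldehyde
Product: 4 3-iodo-4-[(4-methylhepta-1,6-dien-4-yl)oxy]benzaldehyde, via potassium alkoxide 3 (not isolated)
Conditions: 1 (1.1 equiv), KH (1.05 equiv), THF, 0 °C; then 2, THF–DMF (4:1), 0 °C to rt
Reagents that add atoms: none
Why: Nucleophilic aromatic substitution (addition–elimination), in which fluoride para to the formyl group and next to iodine is displaced by the tertiary alkoxide far faster than iodide, just as 4-fluorobenzaldehyde gives 4-tert-butoxybenzaldehyde with potassium tert-butoxide.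

Step 2
Reactants: 4 3-iodo-4-[(4-methylhepta-1,6-dien-4-yl)oxy]benzaldehyde
Product: 6 3-iodo-4-[(4-methylhepta-1,6-dien-4-yl)oxy]phenol, via aryl formate 5 (not isolated)
Conditions: 30% aq H2O2 (1.5 equiv), H2SO4 (10 mol %), MeOH, 0 °C to rt
Reagents that add atoms: hydrogen peroxide, OO
Why: Acid-catalysed Dakin-type (Baeyer–Villiger) oxidation, in which the peroxyhemiacetal of an aldehyde para to an alkoxy donor rearranges by aryl migration, methanolysis of the formate frees the phenol, and hydrogen peroxide without a peracid should leave the two terminal alkenes untouched.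

Step 3
Reactants: 6 3-iodo-4-[(4-methylhepta-1,6-dien-4-yl)oxy]phenol
Product: 7 2-bromo-5-iodo-4-[(4-methylhepta-1,6-dien-4-yl)oxy]phenol
Conditions: NBS (1.0 equiv), MeCN, −20 °C to 0 °C, dark
Reagents that add atoms: N-bromosuccinimide, O=C1CCC(=O)N1Br
Why: Electrophilic aromatic bromination, in which the free hydroxyl directs ortho, the ortho site next to the iodine-bearing carbon is crowded so bromine should enter para to iodine (future C7), and the phenol reacts with NBS much faster than a monosubstituted alkene.

Step 4
Reactants: 7 2-bromo-5-iodo-4-[(4-methylhepta-1,6-dien-4-yl)oxy]phenol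
Product: 8 {2-bromo-5-iodo-4-[(4-methylhepta-1,6-dien-4-yl)oxy]phenoxy}tri(propan-2-yl)silane
Conditions: TIPSCl (1.2 equiv), imidazole (2.5 equiv), DMF, rt
Reagents that add atoms: chlorotri(propan-2-yl)silane (TIPSCl), CC(C)[Si](Cl)(C(C)C)C(C)C
Why: Standard O-silylation of a phenol, giving an ether that should tolerate silver phosphate, ruthenium carbenes, copper hydride, the Grignard reagent and periodate, and that keeps the electron-rich phenol from being oxidised by silver salts.

Step 5
Reactants: 8 {2-bromo-5-iodo-4-[(4-methylhepta-1,6-dien-4-yl)oxy]phenoxy}tri(propan-2-yl)silane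
Product: 9 (2S)-7-bromo-2-methyl-4-methylidene-2-(prop-2-en-1-yl)-6-[tri(propan-2-yl)silyloxy]-3,4-dihydro-2H-chromene
Conditions: Pd(OAc)2 (10 mol %), (R)-BINAP (15 mol %), Ag3PO4 (2 equiv), NMP, 60 °C
Reagents that add atoms: none
Why: Zerovalent palladium formed in situ from Pd(OAc)2 and BINAP inserts into the C–I bond, Ag3PO4 strips iodide to leave a cationic (BINAP)arylpalladium that binds one allyl arm, syn migratory insertion joins C4a to the internal alkene carbon (C4), and bond rotation followed by syn beta-hydride elimination of the C4–H gives the exocyclic methylene. The closest known reaction type is the enantioselective, group-selective (desymmetrising) intramolecular Mizoroki–Heck cyclisation of prochiral dienes under cationic bisphosphine conditions. The pyran ring (O1, C2, C3, C4, C4a, C8a) closes 6-exo-trig, the 7-endo mode being disfavoured by the short tether. C2 is the only lasting stereocentre: the ligand fixes the alkene face at the transient C4 centre, and the chair-like insertion transition state relays this to C2 by picking the arm that leaves the spare allyl group pseudo-equatorial and methyl pseudo-axial, so the ligand antipode decides (S) versus (R). Site selectivity for iodine over bromine rests on the much faster oxidative addition to C–I at 60 °C and on the ortho silyloxy group that crowds C7–Br. Removal of iodide by silver also holds back hydridopalladium re-addition, which would move the new alkene to the endocyclic C3=C4 position or isomerise the spare allyl group.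

Step 6
Reactants: 9 (2S)-7-bromo-2-methyl-4-methylidene-2-(prop-2-en-1-yl)-6-[tri(propan-2-yl)silyloxy]-3,4-dihydro-2H-chromene; 10 methyl acrylate
Product: 11 methyl (2E)-4-{(2S)-7-bromo-2-methyl-4-methylidene-6-[tri(propan-2-yl)silyloxy]-3,4-dihydro-2H-chromen-2-yl}but-2-enoate
Conditions: second-generation Hoveyda–Grubbs catalyst (5 mol %), 10 (5 equiv), 1,4-benzoquinone (10 mol %), CH2Cl2, 40 °C
Reagents that add atoms: none
Why: Olefin cross-metathesis of a monosubstituted alkene with an acrylate is E-selective, the 1,1-disubstituted styrenyl methylene is too hindered to take part and ring closure between the two alkenes would need a bridgehead alkene, and the terminal CH2 leaves as ethene so the arm supplies C1′ and C2′ while the acrylate supplies C3′ and C4′.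

Step 7
Reactants: 11 methyl (2E)-4-{(2S)-7-bromo-2-methyl-4-methylidene-6-[tri(propan-2-yl)silyloxy]-3,4-dihydro-2H-chromen-2-yl}but-2-enoate
Product: 12 methyl 4-{(2S)-7-bromo-2-methyl-4-methylidene-6-[tri(propan-2-yl)silyloxy]-3,4-dihydro-2H-chromen-2-yl}butanoate
Conditions: Cu(OAc)2·H2O (5 mol %), 1,2-bis(diphenylphosphino)benzene (5 mol %), (EtO)2MeSiH (2 equiv), t-BuOH (2 equiv), toluene, rt
Reagents that add atoms: none
Why: Copper hydride conjugate reduction, in which the phosphine-ligated copper hydride adds 1,4 only to the polarised enoate, so the unpolarised exocyclic alkene, the C–Br bond and the silyl ether should survive, a selectivity that hydrogenation or diimide would not guarantee.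

Step 8
Reactants: 12 methyl 4-{(2S)-7-bromo-2-methyl-4-methylidene-6-[tri(propan-2-yl)silyloxy]-3,4-dihydro-2H-chromen-2-yl}butanoate
Product: 14 5-{(2S)-7-bromo-2-methyl-4-methylidene-6-[tri(propan-2-yl)silyloxy]-3,4-dihydro-2H-chromen-2-yl}-2-methylpentan-2-ol, via methyl ketone 13 (not isolated)
Conditions: MeMgBr (3.5 equiv), THF, 0 °C; aq NH4Cl
Reagents that add atoms: methylmagnesium bromide, C[Mg]Br
Why: Double Grignard addition to an ester builds the tertiary carbinol C4′ while C4 is still masked as an alkene, so no ring ketone competes, and MeMgBr does not exchange with an aryl bromide at 0 °C.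

Step 9
Reactants: 14 5-{(2S)-7-bromo-2-methyl-4-methylidene-6-[tri(propan-2-yl)silyloxy]-3,4-dihydro-2H-chromen-2-yl}-2-methylpentan-2-ol
Product: 16 (2S)-7-bromo-2-(4-hydroxy-4-methylpentyl)-2-methyl-6-[tri(propan-2-yl)silyloxy]-2,3-dihydro-4H-chromen-4-one, via vicinal diol 15 (not isolated)
Conditions: OsO4 (2 mol %), NaIO4 (4 equiv), 2,6-lutidine (2 equiv), 1,4-dioxane–H2O (3:1), rt
Reagents that add atoms: osmium tetroxide, O=[Os](=O)(=O)=O; sodium periodate, [Na+].[O-]I(=O)(=O)=O
Why: Lemieux–Johnson oxidative cleavage acts on the only alkene left, the protected arene is not touched as it might be by ozone, and the lutidine-buffered, near-neutral medium should not trigger retro-oxa-Michael opening, so C2 keeps its configuration.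

Step 10
Reactants: 16 (2S)-7-bromo-2-(4-hydroxy-4-methylpentyl)-2-methyl-6-[tri(propan-2-yl)silyloxy]-2,3-dihydro-4H-chromen-4-one
Product: 17 (2S)-7-bromo-6-hydroxy-2-(4-hydroxy-4-methylpentyl)-2-methyl-2,3-dihydro-4H-chromen-4-one (CNP0351288.1)
Conditions: Bu4NF (1.2 equiv), AcOH (1.2 equiv), THF, 0 °C
Reagents that add atoms: none
Why: Fluoride-induced desilylation of an aryl silyl ether is fast at 0 °C, and the acetic acid buffer avoids both enolisation at C3 (which would racemise C2) and acid-induced loss of the tertiary alcohol.

Compound list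
1 | 4-methylhepta-1,6-dien-4-ol | C=CCC(C)(O)CC=C | starting material
2 | 4-fluoro-3-iodobenzaldehyde | O=Cc1ccc(F)c(I)c1 | starting material
3 | potassium 4-methylhepta-1,6-dien-4-olate | C=CCC(C)([O-])CC=C.[K+] | intermediate (not isolated)
4 | 3-iodo-4-[(4-methylhepta-1,6-dien-4-yl)oxy]benzaldehyde | O=Cc1ccc(OC(C)(CC=C)CC=C)c(I)c1 | intermediate
5 | 3-iodo-4-[(4-methylhepta-1,6-dien-4-yl)oxy]phenyl formate | O=COc1ccc(OC(C)(CC=C)CC=C)c(I)c1 | intermediate (not isolated)
6 | 3-iodo-4-[(4-methylhepta-1,6-dien-4-yl)oxy]phenol | Oc1ccc(OC(C)(CC=C)CC=C)c(I)c1 | intermediate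
7 | 2-bromo-5-iodo-4-[(4-methylhepta-1,6-dien-4-yl)oxy]phenol | Oc1cc(I)c(OC(C)(CC=C)CC=C)cc1Br | intermediate
8 | {2-bromo-5-iodo-4-[(4-methylhepta-1,6-dien-4-yl)oxy]phenoxy}tri(propan-2-yl)silane (Heck precursor) | C=CCC(C)(CC=C)Oc1cc(Br)c(O[Si](C(C)C)(C(C)C)C(C)C)cc1I | intermediate
9 | (2S)-7-bromo-2-methyl-4-methylidene-2-(prop-2-en-1-yl)-6-[tri(propan-2-yl)silyloxy]-3,4-dihydro-2H-chromene (Heck product) | C=CC[C@@]1(C)CC(=C)c2cc(O[Si](C(C)C)(C(C)C)C(C)C)c(Br)cc2O1 | intermediate
10 | methyl acrylate | C=CC(=O)OC | starting material
11 | methyl (2E)-4-{(2S)-7-bromo-2-methyl-4-methylidene-6-[tri(propan-2-yl)silyloxy]-3,4-dihydro-2H-chromen-2-yl}but-2-enoate | COC(=O)/C=C/C[C@@]1(C)CC(=C)c2cc(O[Si](C(C)C)(C(C)C)C(C)C)c(Br)cc2O1 | intermediate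
12 | methyl 4-{(2S)-7-bromo-2-methyl-4-methylidene-6-[tri(propan-2-yl)silyloxy]-3,4-dihydro-2H-chromen-2-yl}butanoate | COC(=O)CCC[C@@]1(C)CC(=C)c2cc(O[Si](C(C)C)(C(C)C)C(C)C)c(Br)cc2O1 | intermediate
13 | 5-{(2S)-7-bromo-2-methyl-4-methylidene-6-[tri(propan-2-yl)silyloxy]-3,4-dihydro-2H-chromen-2-yl}pentan-2-one | CC(=O)CCC[C@@]1(C)CC(=C)c2cc(O[Si](C(C)C)(C(C)C)C(C)C)c(Br)cc2O1 | intermediate (not isolated)
14 | 5-{(2S)-7-bromo-2-methyl-4-methylidene-6-[tri(propan-2-yl)silyloxy]-3,4-dihydro-2H-chromen-2-yl}-2-methylpentan-2-ol | CC(C)(O)CCC[C@@]1(C)CC(=C)c2cc(O[Si](C(C)C)(C(C)C)C(C)C)c(Br)cc2O1 | intermediate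
15 | (2S)-7-bromo-4-(hydroxymethyl)-2-(4-hydroxy-4-methylpentyl)-2-methyl-6-[tri(propan-2-yl)silyloxy]-3,4-dihydro-2H-chromen-4-ol (both C4 epimers) | CC(C)(O)CCC[C@@]1(C)CC(O)(CO)c2cc(O[Si](C(C)C)(C(C)C)C(C)C)c(Br)cc2O1 | intermediate (not isolated)
16 | (2S)-7-bromo-2-(4-hydroxy-4-methylpentyl)-2-methyl-6-[tri(propan-2-yl)silyloxy]-2,3-dihydro-4H-chromen-4-one | CC(C)(O)CCC[C@@]1(C)CC(=O)c2cc(O[Si](C(C)C)(C(C)C)C(C)C)c(Br)cc2O1 | intermediate
17 | (2S)-7-bromo-6-hydroxy-2-(4-hydroxy-4-methylpentyl)-2-methyl-2,3-dihydro-4H-chromen-4-one | CC(C)(O)CCC[C@@]1(C)CC(=O)c2cc(O)c(Br)cc2O1 | target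

Total step count: 10
Longest linear sequence: 10 steps (from 1 and 2 to 17)

Steps most likely to fail

1. **Step 5.** Methyl and allyl differ little in size in the chair-like insertion transition state, so the two enantiotopic arms may be told apart poorly. Hydridopalladium re-addition may also move the exocyclic double bond into the ring. The fallback replaces asymmetric catalysis by resolution and sets out from 8.
   - Cyclisation with Pd(OAc)2, 1,3-bis(diphenylphosphino)propane and Ag3PO4 in NMP should give racemic 2-allyl-4-methylenechroman F1.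
   - F1 is separated by preparative chromatography on a chiral stationary phase (amylose carbamate, supercritical CO2/2-propanol).
   - The (S)-enantiomer is 9, where the route is rejoined.

2. **Step 2.** Hydride rather than aryl migration in the peroxyhemiacetal may lead to the benzoate oxidation level, and the acid may ionise the tertiary ether. The fallback sets out from 3 and brings the phenol oxygen in by a nucleophilic oxidation of boron.
   - Alkoxide 3 is combined with purchased 1-fluoro-2-iodo-4-nitrobenzene F2 (THF, 0 °C) in a nitro-activated substitution to give nitro ether F3.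
   - Fe powder and NH4Cl in aqueous ethanol reduce F3 to aniline F4.
   - Aprotic diazotisation–borylation (t-BuONO, B2pin2, MeCN) gives pinacol boronate F5. The aryl radical involved sits para to the ether oxygen, out of reach of the allyl arms.
   - NaBO3·4H2O in THF–water, which ignores alkenes, converts F5 into phenol 6, where the route is rejoined.

3. **Step 1.** The alkoxide may add to the formyl group and start hydride transfer between aldehyde molecules (Tishchenko or Cannizzaro type) before fluoride is displaced. The fallback sets out from 3 and uses an activating group that cannot pass on hydride.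
   - Alkoxide 3 and purchased 4-fluoro-3-iodobenzonitrile F6 (THF–DMF, 0 °C to rt) should give nitrile ether F7.
   - i-Bu2AlH (toluene, −78 °C) followed by mild aqueous hydrolysis of the aluminium imine gives aldehyde 4, where the route is rejoined.

Further compounds
F1 | step 5 | racemic 7-bromo-2-methyl-4-methylidene-2-(prop-2-en-1-yl)-6-[tri(propan-2-yl)silyloxy]-3,4-dihydro-2H-chromene | C=CCC1(C)CC(=C)c2cc(O[Si](C(C)C)(C(C)C)C(C)C)c(Br)cc2O1
F2 | step 2 | 1-fluoro-2-iodo-4-nitrobenzene (purchased) | O=[N+]([O-])c1ccc(F)c(I)c1
F3 | step 2 | 2-iodo-1-[(4-methylhepta-1,6-dien-4-yl)oxy]-4-nitrobenzene | O=[N+]([O-])c1ccc(OC(C)(CC=C)CC=C)c(I)c1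
F4 | step 2 | 3-iodo-4-[(4-methylhepta-1,6-dien-4-yl)oxy]aniline | Nc1ccc(OC(C)(CC=C)CC=C)c(I)c1
F5 | step 2 | 2-{3-iodo-4-[(4-methylhepta-1,6-dien-4-yl)oxy]phenyl}-4,4,5,5-tetramethyl-1,3,2-dioxaborolane | CC1(C)OB(OC1(C)C)c1ccc(OC(C)(CC=C)CC=C)c(I)c1
F6 | step 1 | 4-fluoro-3-iodobenzonitrile (purchased) | N#Cc1ccc(F)c(I)c1
F7 | step 1 | 3-iodo-4-[(4-methylhepta-1,6-dien-4-yl)oxy]benzonitrile | N#Cc1ccc(OC(C)(CC=C)CC=C)c(I)c1
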